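**Plan**

- Numbering follows the naphthoquinone: ring B is the quinone ring (C1–C4), ring A the benzenoid ring (C5–C8). C7 of ring A is a bare CH between C6–OMe and C8–aryl, so ring A is the C2=C3 bond of a 2-methoxy-3-arylindene with one carbon inserted.
- Retrosynthesis: quinone ring B back to a 1,2,4-trimethoxyarene; C7–H back to C7–Br; cut C6–C7 and C7–C8, removing C7 as dibromocarbene.
- Further cuts: the enol-ether O–Me and the C2 oxygen (via a 1-aryl-2-indanone), the C8–aryl bond (Grignard addition to a 1-indanone), the indanone acyl–arene bond (Friedel–Crafts) and the side-chain C=C (Knoevenagel).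
- Forward: ring B is the 2,4,5-trimethoxyphenyl ring of the starting aldehyde; the five-membered ring is closed by Friedel–Crafts acylation, arylated, oxygenated at C2 and O-methylated; carbene insertion enlarges it to ring A; debromination and oxidation of ring B finish.
- Stereochemistry: the target has no stereocenter; the stereocenters of intermediates are racemic and all are removed by the ring expansion.

Key step: step 7

Remark: the veratryl ring has no ortho substituent, so the biaryl axis is taken as freely rotating and nothing stereochemical has to be controlled. Racemic ring-fused intermediates are drawn as one enantiomer.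

**Step 1**
Reactants: 1 2,4,5-trimethoxybenzaldehyde; 2 malonic acid
Product: 4 (E)-3-(2,4,5-trimethoxyphenyl)prop-2-enoic acid, via arylidenemalonic acid 3 (not isolated)
Conditions: pyridine, piperidine (cat.), 100 °C
Reagents that add atoms: none
Why: Knoevenagel condensation in the Doebner modification, in which the arylidenemalonic acid decarboxylates in hot pyridine to the E-cinnamic acid, a standard outcome for electron-rich benzaldehydes.

**Step 2**
Reactants: 4 (E)-3-(2,4,5-trimethoxyphenyl)prop-2-enoic acid
Product: 5 3-(2,4,5-trimethoxyphenyl)propanoic acid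
Conditions: H2 (1 atm), 10% Pd/C, EtOAc/MeOH, rt
Reagents that add atoms: none
Why: Heterogeneous catalytic hydrogenation of the conjugated C=C bond should proceed under conditions that leave the arene, the methyl ethers and the acid untouched.

**Step 3**
Reactants: 5 3-(2,4,5-trimethoxyphenyl)propanoic acid
Product: 6 4,6,7-trimethoxy-2,3-dihydro-1H-inden-1-one
Conditions: P2O5/MeSO3H (Eaton's reagent), rt → 50 °C
Reagents that add atoms: none
Why: Intramolecular Friedel–Crafts acylation can only close the five-membered ring at the single free position ortho to the side chain, which is activated by the neighbouring methoxy group, as in the analogous cyclization of 3-(2,5-dimethoxyphenyl)propanoic acid.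

**Step 4**
Reactants: 6 4,6,7-trimethoxy-2,3-dihydro-1H-inden-1-one; 7 4-bromoveratrole (4-bromo-1,2-dimethoxybenzene)
Product: 10 3-(3,4-dimethoxyphenyl)-4,5,7-trimethoxy-1H-indene, via 3,4-dimethoxyphenylmagnesium bromide 8 (not isolated), via tertiary indanol 9 (not isolated)
Conditions: 7, Mg, THF, 50 °C; then 6, CeCl3, THF, 0 °C; 1 M HCl; then TsOH·H2O (cat.), toluene, 80 °C
Reagents that add atoms: none
Why: Grignard 1,2-addition under organocerium conditions (CeCl3 suppresses enolization of the peri-hindered indanone) followed by acid-catalysed E1 dehydration of the doubly benzylic tertiary alcohol should give the conjugated 3-arylindene.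

**Step 5**
Reactants: 10 3-(3,4-dimethoxyphenyl)-4,5,7-trimethoxy-1H-indene
Product: 12 1-(3,4-dimethoxyphenyl)-4,6,7-trimethoxy-1,3-dihydro-2H-inden-2-one (racemic), via indene epoxide 11 (not isolated)
Conditions: dimethyldioxirane (acetone solution), CH2Cl2, −20 °C; then BF3·OEt2 (cat.), CH2Cl2, −40 → 0 °C
Reagents that add atoms: dimethyldioxirane, CC1(C)OO1
Why: Epoxidation of the electron-rich trisubstituted styrene by the neutral dioxirane followed by Meinwald rearrangement, in which BF3 opens the epoxide at the doubly benzylic carbon and a 1,2-hydride shift from C2 gives the 2-indanone; the one stereocenter formed is racemic and is erased in step 6.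

**Step 6**
Reactants: 12 1-(3,4-dimethoxyphenyl)-4,6,7-trimethoxy-1,3-dihydro-2H-inden-2-one
Product: 14 3-(3,4-dimethoxyphenyl)-2,4,5,7-tetramethoxy-1H-indene, via dimethyl ketal 13 (not isolated)
Conditions: HC(OMe)3, TsOH·H2O (cat.), toluene, 60 °C; then 110 °C with distillation of MeOH
Reagents that add atoms: trimethyl orthoformate, COC(OC)OC
Why: Acid-catalysed ketalization with the orthoformate and thermal loss of methanol (enol ether formation via the dimethyl ketal, as used for 2-indanone itself) run under equilibrating conditions, which should settle on the tetrasubstituted C2=C3 isomer conjugated with both arenes.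

**Step 7**
Reactants: 14 3-(3,4-dimethoxyphenyl)-2,4,5,7-tetramethoxy-1H-indene; 15 bromoform
Product: 17 2-bromo-1-(3,4-dimethoxyphenyl)-3,5,7,8-tetramethoxynaphthalene, via dibromocyclopropane 16 (not isolated)
Conditions: KOtBu (added in portions), pentane, −20 °C → rt
Reagents that add atoms: none
Why: KOtBu removes HBr from bromoform by α-elimination, and the electrophilic singlet dibromocarbene adds in a concerted [2+1] cheletropic manner to the C2=C3 enol-ether bond of 14 to give the cis-fused dibromocyclopropane 16. The endo bromide then ionizes with disrotatory two-electron electrocyclic opening of the cyclopropane, which breaks the former C2–C3 bond and leaves a cyclic 2-bromoallyl cation stabilized by the methoxy group at one terminus and two aryl groups at the other; loss of a proton from the adjacent CH2 to the second equivalent of base aromatizes the ring. Ring A therefore arises by enlargement of the five-membered ring (cleavage of the shared bond of the bicyclo[3.1.0] unit) and not by an end-to-end cyclization; the carbene carbon becomes C7 with the new bonds C6–C7 and C7–C8 (indene C2 becomes C6, indene C3 becomes C8). The closest known reaction type is the dihalocarbene ring expansion of indenes and cyclic enol ethers to 2-halonaphthalenes (Ciamician–Dennstedt-type one-carbon insertion). No stereocenter remains in the product; the two in 16 are cis by ring fusion and are lost on opening. The step needs chemoselectivity for the enol-ether alkene over the methoxyarenes and over deprotonation of the indene CH2 (an indenyl anion would take up the carbon on the wrong side): the tetrasubstituted alkoxy/aryl alkene is the most nucleophilic π bond, slow addition of base to excess bromoform (by far the stronger acid) at low temperature in pentane should keep the indene neutral, and the regiochemistry of the new ring is fixed by the position of the double bond.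

**Step 8**
Reactants: 17 2-bromo-1-(3,4-dimethoxyphenyl)-3,5,7,8-tetramethoxynaphthalene
Product: 19 1-(3,4-dimethoxyphenyl)-3,5,7,8-tetramethoxynaphthalene, via aryllithium 18 (not isolated)
Conditions: n-BuLi, THF, −78 °C; then H2O
Reagents that add atoms: none
Why: Bromine–lithium exchange is fast at −78 °C even for a doubly ortho-flanked bromide, and protonation of the aryllithium (stabilized by the ortho methoxy group) should give the C7–H compound while the methyl ethers stay inert.

**Step 9**
Reactants: 19 1-(3,4-dimethoxyphenyl)-3,5,7,8-tetramethoxynaphthalene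
Product: 20 8-(3,4-dimethoxyphenyl)-2,6-dimethoxynaphthalene-1,4-dione (CNP0128574.0)
Conditions: (NH4)2Ce(NO3)6 (2.2 equiv), MeCN/H2O, 0 °C
Reagents that add atoms: water, O
Why: Oxidative demethylation by tetravalent cerium should attack the 1,2,4-trimethoxy ring, the most electron-rich site, and convert its para pair of methoxy groups (C1 and C4) into the 1,4-quinone with oxygen from water, leaving C2–OMe as the vinylogous ester, as is usual for 1,2,4-trimethoxyarenes.

**Compound list**

1 | 2,4,5-trimethoxybenzaldehyde | COc1cc(OC)c(C=O)cc1OC | starting material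
2 | malonic acid | OC(=O)CC(=O)O | starting material
3 | 2-(2,4,5-trimethoxybenzylidene)malonic acid (formed in the flask) | COc1cc(OC)c(C=C(C(=O)O)C(=O)O)cc1OC | intermediate
4 | (E)-3-(2,4,5-trimethoxyphenyl)prop-2-enoic acid | COc1cc(OC)c(/C=C/C(=O)O)cc1OC | intermediate
5 | 3-(2,4,5-trimethoxyphenyl)propanoic acid | COc1cc(OC)c(CCC(=O)O)cc1OC | intermediate
6 | 4,6,7-trimethoxy-2,3-dihydro-1H-inden-1-one | COc1cc(OC)c2c(c1OC)C(=O)CC2 | intermediate
7 | 4-bromoveratrole (4-bromo-1,2-dimethoxybenzene) | COc1ccc(Br)cc1OC | starting material
8 | 3,4-dimethoxyphenylmagnesium bromide (formed in the flask) | COc1ccc([Mg]Br)cc1OC | intermediate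
9 | 1-(3,4-dimethoxyphenyl)-4,6,7-trimethoxy-2,3-dihydro-1H-inden-1-ol (racemic; formed in the flask) | COc1cc(OC)c2c(c1OC)C(O)(c1ccc(OC)c(OC)c1)CC2 | intermediate
10 | 3-(3,4-dimethoxyphenyl)-4,5,7-trimethoxy-1H-indene | COc1cc(OC)c2c(c1OC)C(c1ccc(OC)c(OC)c1)=CC2 | intermediate
11 | 1a-(3,4-dimethoxyphenyl)-2,3,5-trimethoxy-6,6a-dihydro-1aH-indeno[1,2-b]oxirene (2,3-epoxide of 10; racemic, cis-fused; formed in the flask) | COc1cc(OC)c2c(c1OC)[C@]1(c3ccc(OC)c(OC)c3)O[C@@H]1C2 | intermediate
12 | 1-(3,4-dimethoxyphenyl)-4,6,7-trimethoxy-1,3-dihydro-2H-inden-2-one (racemic) | COc1cc(OC)c2c(c1OC)C(c1ccc(OC)c(OC)c1)C(=O)C2 | intermediate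
13 | 1-(3,4-dimethoxyphenyl)-2,2,4,6,7-pentamethoxy-2,3-dihydro-1H-indene (dimethyl ketal of 12; racemic; formed in the flask) | COc1cc(OC)c2c(c1OC)C(c1ccc(OC)c(OC)c1)C(OC)(OC)C2 | intermediate
14 | 3-(3,4-dimethoxyphenyl)-2,4,5,7-tetramethoxy-1H-indene | COc1cc(OC)c2c(c1OC)C(c1ccc(OC)c(OC)c1)=C(OC)C2 | intermediate
15 | bromoform | BrC(Br)Br | starting material
16 | 1,1-dibromo-1a-(3,4-dimethoxyphenyl)-2,3,5,6a-tetramethoxy-1,1a,6,6a-tetrahydrocyclopropa[a]indene (carbene adduct of 14; racemic, cis-fused; formed in the flask) | COc1cc(OC)c2c(c1OC)[C@]1(c3ccc(OC)c(OC)c3)C(Br)(Br)[C@]1(OC)C2 | intermediate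
17 | 2-bromo-1-(3,4-dimethoxyphenyl)-3,5,7,8-tetramethoxynaphthalene | COc1cc2c(OC)cc(OC)c(OC)c2c(-c2ccc(OC)c(OC)c2)c1Br | intermediate
18 | [1-(3,4-dimethoxyphenyl)-3,5,7,8-tetramethoxynaphthalen-2-yl]lithium (formed in the flask) | [Li]c1c(OC)cc2c(OC)cc(OC)c(OC)c2c1-c1ccc(OC)c(OC)c1 | intermediate
19 | 1-(3,4-dimethoxyphenyl)-3,5,7,8-tetramethoxynaphthalene | COc1cc(-c2ccc(OC)c(OC)c2)c2c(OC)c(OC)cc(OC)c2c1 | intermediate
20 | 8-(3,4-dimethoxyphenyl)-2,6-dimethoxynaphthalene-1,4-dione | COC1=CC(=O)c2cc(OC)cc(-c3ccc(OC)c(OC)c3)c2C1=O | target

**Step count and risks**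

Total step count: 9. Longest linear sequence: 9 steps (1 → 20).

Steps most likely to fail:

1. Step 7. Deprotonation of the indene CH2 may compete with carbene generation, which would migrate the double bond or insert the carbon on the wrong side. The hindered tetrasubstituted alkene may also be cyclopropanated slowly, and the enol ether may hydrolyse. The fallback sets out from 12 and makes the same two bonds without base or halogen. Silylation (Me3SiCl, Et3N, DMF) should give the silyl enol ether 3-(3,4-dimethoxyphenyl)-4,5,7-trimethoxy-2-(trimethylsilyloxy)-1H-indene F1. Simmons–Smith cyclopropanation under Furukawa conditions (Et2Zn, CH2I2, CH2Cl2) should give the siloxycyclopropane 1a-(3,4-dimethoxyphenyl)-2,3,5-trimethoxy-6a-(trimethylsilyloxy)-1,1a,6,6a-tetrahydrocyclopropa[a]indene F2. Oxidation with FeCl3 in DMF (Saegusa–Ito ring enlargement) cleaves the internal cyclopropane bond; after proton loss the ring-enlarged enone tautomerizes to the naphthol 4-(3,4-dimethoxyphenyl)-5,6,8-trimethoxynaphthalen-2-ol F3. O-Methylation (MeI, K2CO3, acetone) comes back to the route at 19, so step 8 is no longer needed.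

2. Step 6. Loss of methanol from the ketal may be incomplete, the acid equilibrium may place the double bond on the CH2 side, or the 2-indanone may self-condense under acid. The fallback sets out from 12 and fixes the double-bond position kinetically. KN(SiMe3)2 in THF/DMPU at −78 °C removes the doubly benzylic proton to give the enolate potassium 3-(3,4-dimethoxyphenyl)-4,5,7-trimethoxy-1H-inden-2-olate F4. Trapping on oxygen with the hard electrophile dimethyl sulfate comes back to the route at 14.

3. Step 9. Oxidative demethylation may run across the ortho pair (C1/C2) instead of the para pair (C1/C4) of methoxy groups, and the veratryl ring may be oxidized in competition. The fallback sets out from 19 and uses a thermodynamic funnel. The CAN oxidation is taken to full conversion without regard to the ortho/para outcome, giving 20 mixed with the ortho-quinone 8-(3,4-dimethoxyphenyl)-4,6-dimethoxynaphthalene-1,2-dione F5. Both are vinylogous esters, and 1 M NaOH in THF/H2O followed by acid should hydrolyse them to the single hydroxyquinone 8-(3,4-dimethoxyphenyl)-2-hydroxy-6-methoxynaphthalene-1,4-dione F6. Equilibrating methylation with MeOH/HCl at reflux favours the 2-methoxy-1,4-quinone and comes back to the route at 20.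

**Further compounds**

F1 | step 7 | 3-(3,4-dimethoxyphenyl)-4,5,7-trimethoxy-2-(trimethylsilyloxy)-1H-indene | COc1cc(OC)c2c(c1OC)C(c1ccc(OC)c(OC)c1)=C(O[Si](C)(C)C)C2
F2 | step 7 | 1a-(3,4-dimethoxyphenyl)-2,3,5-trimethoxy-6a-(trimethylsilyloxy)-1,1a,6,6a-tetrahydrocyclopropa[a]indene (racemic, cis-fused) | COc1cc(OC)c2c(c1OC)[C@]1(c3ccc(OC)c(OC)c3)C[C@]1(O[Si](C)(C)C)C2
F3 | step 7 | 4-(3,4-dimethoxyphenyl)-5,6,8-trimethoxynaphthalen-2-ol | COc1cc(OC)c2cc(O)cc(-c3ccc(OC)c(OC)c3)c2c1OC
F4 | step 6 | potassium 3-(3,4-dimethoxyphenyl)-4,5,7-trimethoxy-1H-inden-2-olate | COc1cc(OC)c2c(c1OC)C(c1ccc(OC)c(OC)c1)=C([O-])C2.[K+]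
F5 | step 9 | 8-(3,4-dimethoxyphenyl)-4,6-dimethoxynaphthalene-1,2-dione | COC1=CC(=O)C(=O)c2c(-c3ccc(OC)c(OC)c3)cc(OC)cc12
F6 | step 9 | 8-(3,4-dimethoxyphenyl)-2-hydroxy-6-methoxynaphthalene-1,4-dione | OC1=CC(=O)c2cc(OC)cc(-c3ccc(OC)c(OC)c3)c2C1=O
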